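The quinone ring (C1–C6, carbonyls at C1 and C4, nonadecyl at C2) is cut into a four-carbon half, C3–C4(O)–C5–C6, and a two-carbon half, C1–C2 with its chain. The key step exploits the fact that C3–C6 is the skeleton of a 2-oxygenated butadiene and C1–C2 that of an alkyne. A regioselective Diels–Alder reaction of Danishefsky's diene with docos-2-ynal forms C2–C3 and C1–C6 at once. After loss of methanol it delivers the whole benzenoid ring. The precursor is an open-chain ynal. Its formyl group on C1 activates and orients the alkyne and serves as a latent oxygen, which Dakin oxidation exchanges for OH before the hydroquinone is oxidised.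

Key step: step 2

Remark: the side chain is read as the unbranched C19H39 (nonadecyl) group. The target has no stereocentre, so no stereocontrol is needed.

Step 1
Reactants: 1 propyne; 2 1-bromooctadecane
Product: 5 docos-2-ynal, via 1,3-dilithiopropyne 3 (not isolated), via lithium henicos-1-yn-1-ide 4 (not isolated)
Conditions: 1, n-BuLi (2.1 equiv), TMEDA, Et2O/hexane, −78 °C to rt; 2, THF, 0 °C to rt; DMF, −20 °C to rt; inverse quench into cold 1 M HCl
Reagents that add atoms: N,N-dimethylformamide, CN(C)C=O
Why: Double deprotonation of propyne gives a dianion whose sp3 carbanion is by far the more nucleophilic site, so SN2 alkylation by the primary bromide takes place there and leaves lithium acetylide 4, which adds to DMF and releases the ynal on acidic quench (dianion alkylation followed by acetylide formylation); the acid quench also keeps dimethylamine protonated and away from the ynal.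

Step 2
Reactants: 5 docos-2-ynal; 6 (E)-1-methoxy-3-(trimethylsilyloxy)buta-1,3-diene (Danishefsky's diene)
Product: 9 4-hydroxy-2-nonadecylbenzaldehyde, via cyclohexa-1,4-diene cycloadduct 7 (not isolated), via aryl trimethylsilyl ether 8 (not isolated)
Conditions: 6 (2 equiv), toluene, 110 °C, sealed tube, no Lewis acid; then 1 M HCl, THF, rt
Reagents that add atoms: none
Why: A concerted, asynchronous thermal [4π+2π] cycloaddition (Diels–Alder reaction of a 1-alkoxy-3-silyloxydiene with an acetylenic carbonyl compound, a known route to 4-hydroxyaryl carbonyl compounds) joins the CH2 terminus of the diene to the chain-bearing alkyne carbon (ring C3–C2) and the methoxy-bearing terminus to the formyl-bearing alkyne carbon (ring C6–C1). The one ring formed, the six-membered carbocycle, is closed by suprafacial addition of both diene termini to one π bond of the alkyne, so no endo/exo question arises. Regioselectivity is needed and is secured by matched polarisation: both oxygen donors raise the HOMO coefficient at the CH2 terminus, and the formyl group places the largest LUMO coefficient on the β-alkyne carbon that carries the chain, so the oxygen ends para and the chain ortho to CHO. Chemoselectivity for C≡C over the aldehyde C=O is also needed and is served by leaving out any Lewis acid, as in the thermal reactions of this diene with enals. The single stereocentre of 7 (C–OMe, racemic) is erased when methanol is lost to give arene 8, a step driven by aromatisation, and dilute acid then cleaves the silyl ether.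

Step 3
Reactants: 9 4-hydroxy-2-nonadecylbenzaldehyde
Product: 12 2-nonadecyl-1,4-benzoquinone, via aryl formate 10 (not isolated), via 2-nonadecylhydroquinone 11 (not isolated)
Conditions: 30% H2O2 (1.1 equiv), NaOH, THF/H2O, N2, 0 °C to rt; then H2SO4 to pH 2, I2 (5 mol %), 30% H2O2 (1.5 equiv), rt
Reagents that add atoms: hydrogen peroxide, OO
Why: Dakin oxidation, in which hydroperoxide adds to the formyl group, the electron-rich para-hydroxyaryl group migrates from carbon to oxygen and formate 10 is saponified to hydroquinone 11, is followed after acidification by the iodine-catalysed H2O2 oxidation of hydroquinones to quinones, so one oxidant serves both stages and no other group in the molecule is oxidisable.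

Compound list
1 | propyne | CC#C | starting material
2 | 1-bromooctadecane | CCCCCCCCCCCCCCCCCCBr | starting material
3 | 1,3-dilithiopropyne | [Li]CC#C[Li] | intermediate
4 | lithium henicos-1-yn-1-ide | CCCCCCCCCCCCCCCCCCCC#C[Li] | intermediate
5 | docos-2-ynal | CCCCCCCCCCCCCCCCCCCC#CC=O | intermediate
6 | (E)-1-methoxy-3-(trimethylsilyloxy)buta-1,3-diene (Danishefsky's diene) | CO/C=C/C(=C)O[Si](C)(C)C | starting material
7 | 6-methoxy-2-nonadecyl-4-(trimethylsilyloxy)cyclohexa-1,4-diene-1-carbaldehyde (racemic) | CCCCCCCCCCCCCCCCCCCC1=C(C=O)C(OC)C=C(O[Si](C)(C)C)C1 | intermediate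
8 | 2-nonadecyl-4-(trimethylsilyloxy)benzaldehyde | CCCCCCCCCCCCCCCCCCCc1cc(O[Si](C)(C)C)ccc1C=O | intermediate
9 | 4-hydroxy-2-nonadecylbenzaldehyde | CCCCCCCCCCCCCCCCCCCc1cc(O)ccc1C=O | intermediate
10 | 4-hydroxy-2-nonadecylphenyl formate | CCCCCCCCCCCCCCCCCCCc1cc(O)ccc1OC=O | intermediate
11 | 2-nonadecylbenzene-1,4-diol (2-nonadecylhydroquinone) | CCCCCCCCCCCCCCCCCCCc1cc(O)ccc1O | intermediate
12 | 2-nonadecyl-1,4-benzoquinone (2-nonadecylcyclohexa-2,5-diene-1,4-dione) | CCCCCCCCCCCCCCCCCCCC1=CC(=O)C=CC1=O | target

Total step count: 3
Longest linear sequence: 3 steps (1 and 2 to 5, 5 to 9, 9 to 12)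

Steps most likely to fail

(a) The cycloaddition, step 2. The β-alkyl group slows the addition. Thermal decay of the diene, or hetero-Diels–Alder addition to the formyl C=O, may then outrun the reaction at the triple bond. The fallback changes the activating group and sets out from lithium acetylide 4.
- Acylation with N-methoxy-N-methylacetamide should give tricos-3-yn-2-one F1. Its ketone does not act as a heterodienophile under thermal conditions and tolerates harsher heating (xylene, 140 °C).
- Cycloaddition with 6 and acid work-up should give 1-(4-hydroxy-2-nonadecylphenyl)ethan-1-one F2.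
- Dakin oxidation of this para-hydroxyaryl ketone (H2O2, NaOH) brings the route back at hydroquinone 11.

(b) The dianion sequence, step 1. Several things may go wrong:
- The second deprotonation may be incomplete.
- Alkylation may occur through the allenyl form of the dianion.
- Leftover n-BuLi may consume the bromide or DMF.
- Amine may add to the ynal during the quench.

The fallback replaces the dianion by a terminally blocked monoanion and sets out from bromide 2.
- Lithiated 1-(trimethylsilyl)propyne (n-BuLi, THF, −78 °C) is alkylated with 2 to give trimethyl(henicos-1-yn-1-yl)silane F3.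
- K2CO3 in MeOH removes silicon to give henicos-1-yne F4, which can be purified.
- Deprotonation with one equivalent of n-BuLi comes back at 4.

(c) The oxidation sequence, step 3. If the hydroquinone is oxidised too early in the alkaline peroxide, the quinone may be epoxidised and the ring degraded. The long chain may also keep the phenolate out of the aqueous phase and stall the aryl migration. The fallback avoids a free hydroquinone in base and sets out from 9.
- O-methylation (iodomethane, K2CO3, acetone) gives 4-methoxy-2-nonadecylbenzaldehyde F5.
- Baeyer–Villiger oxidation with mCPBA in CH2Cl2 gives 4-methoxy-2-nonadecylphenyl formate F6.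
- Methanolysis (K2CO3, MeOH) gives 4-methoxy-2-nonadecylphenol F7.
- Oxidative demethylation with (NH4)2Ce(NO3)6 in MeCN/H2O comes back at 12.

Further compounds
F1 | step 2 | tricos-3-yn-2-one | CCCCCCCCCCCCCCCCCCCC#CC(C)=O
F2 | step 2 | 1-(4-hydroxy-2-nonadecylphenyl)ethan-1-one | CCCCCCCCCCCCCCCCCCCc1cc(O)ccc1C(C)=O
F3 | step 1 | trimethyl(henicos-1-yn-1-yl)silane | CCCCCCCCCCCCCCCCCCCC#C[Si](C)(C)C
F4 | step 1 | henicos-1-yne | CCCCCCCCCCCCCCCCCCCC#C
F5 | step 3 | 4-methoxy-2-nonadecylbenzaldehyde | CCCCCCCCCCCCCCCCCCCc1cc(OC)ccc1C=O
F6 | step 3 | 4-methoxy-2-nonadecylphenyl formate | CCCCCCCCCCCCCCCCCCCc1cc(OC)ccc1OC=O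
F7 | step 3 | 4-methoxy-2-nonadecylphenol | CCCCCCCCCCCCCCCCCCCc1cc(OC)ccc1O
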